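If you have to call these two flasks, begin with the earlier run.

in all of them: substrate 0.10 M; first nucleophile 0.105 M
- south-west: solid second nucleophile 0.025 M; temperature 55 °C; run made earlier
- Sunday's: solid second nucleophile 0.0500 M; temperature 55 °C; time 10 h
- Friday's: solid second nucleophile 0.0500 M; temperature 25 °C; time 10 h

- south-west (time / min: target / %, other capture product / %): 8.00: 25, 1; 15.0: 38, 4; 25.0: 47, 4; 30.0: 50, 7; 40.0: 53, 6; 50.0: 56, 7; 60.0: 55, 8

(scatter of a reading: 1.5 percentage points)

- in percentages every species weighs as the substrate in it: one side product counts as two
- at the start none of the solid second nucleophile is in solution
- the earlier runs do not show what temperature does; that part of a forecast is a guess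

1. which flask leads in share of target in all that became target or other capture product or solvolysis product or side product ("all alike" within 1.5 percentage points) (Sunday's / Friday's / all alike)
2. share of target in all that became target or other capture product or solvolysis product or side product, Sunday's
3. share of target in all that became target or other capture product or solvolysis product or side product, Friday's

The south-west run flattens out. Its last two readings average 55.5% target and 7.50% other capture product, so the readings put the unseen part at about 37.0%. But if each target spends one first nucleophile, the first nucleophile falls as target forms, so you replace its curve by the mean of its start and end levels, 0.0772 M. Mean level times unseen over target then reads about 0.0515 M, with the scatter of the readings in it. Call this the half-capture concentration, the level of first nucleophile at which target and unseen loss form equally; it is a selectivity factor in concentration form. So at 55 °C, with this substrate charge, target over unseen should equal mean first nucleophile over that level. Sunday's has the same charges of substrate and first nucleophile and the same temperature, so you expect its ratio near 1.50. Friday's runs at 25 °C, cooler, and the earlier run doesn't show how the level moves, so any figure there is a guess.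

The forecast puts Sunday's ahead, with 52% against 46% for Friday's, and adds: “The temperature effect on selectivity is a guess”.

The flasks give 62.5% for Sunday's and 55.3% for Friday's, so Sunday's leads.

    substrate → intermediate (k = 0.00140 /min, Ea = 103 kJ/mol)
    first nucleophile + intermediate → target (k = 0.870 /M/min, Ea = 55.0 kJ/mol)
    second nucleophile + intermediate → other capture product (k = 2.40 /M/min, Ea = 61.0 kJ/mol)
    intermediate → solvolysis product (k = 0.00840 /min, Ea = 83.0 kJ/mol)
    solid second nucleophile ⇌ second nucleophile, rate k5*(cs5 - [second nucleophile]) while solid is left; crystals form when [second nucleophile] > cs5 (solubility = 24.0 mM, k = 0.0150 /min)
    substrate + target → side product (k = 0.00190 /M/min, Ea = 81.0 kJ/mol)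
    intermediate → decomposed reagent (k = 0.00120 /min, Ea = 108 kJ/mol)
    (constants at 25 °C)

In Sunday's, 57.4% target and 8.55% other capture product leave 34.0%, a ratio of 1.69. Its first nucleophile ends at 44% of its charge, so the mean over the half-capture concentration gives 1.46. The neighbour like Sunday's, charged with 0.042 M first nucleophile, ends at 23% of that charge, so the same reckoning gives 0.502. Its 31.5% target and 11.7% other capture product give a ratio of 0.555. In that neighbour, solvolysis product stands at 40.3%, more than target.

(The readings were generated by integration from invented constants.)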